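At early times the rate goes with free catalyst and with both partners, so I integrate that one rate in closed form. Let x be product as a fraction of the starting material charged, and ρ = 0.800 the reagent charge on that scale (reagent is the limiting reagent). The reach is then

G = ln[ρ(1 − x)/(ρ − x)] / (1 − ρ)

While the catalyst holds, G grows as catalyst charge times time, which I call catalyst-time.

common to all: starting material 0.150 M; reagent 0.120 M

| charge | free catalyst | time |
|---|---|---|
| ochre | 0.00750 M |  |
| green | 0.00370 M |  |
| red | 0.00160 M | 160 h |

| ochre run: time / h | ochre run: [product] / M | green run: time / h | green run: [product] / M |
|---|---|---|---|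
| 32 | 0.0756 | 32 | 0.0578 |
| 64 | 0.0888 | 64 | 0.0727 |
| 96 | 0.0931 | 96 | 0.0800 |
| 130 | 0.0957 | 130 | 0.0837 |
| 160 | 0.0967 | 160 | 0.0854 |

(readings scatter by 4 × 10⁻⁴ M)

1. how the opening rate goes with [free catalyst] round the charge of the ochre run: the exponent of the rate at two percent of starting material gone to product
2. product in the red run at 160 h, as a share of the starting material charged

- Overall: starting material + reagent -> product, with free catalyst as catalyst.
- Constant volume, constant temperature.
- Readings of a species count what is bound in complexes too.
- "The second partner" is reagent.
- An order is taken over about fifteen percent of the charge, up and down.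

Ochre at 64 h and green at 130 h have equal catalyst-time. Their reaches are close, so I take the opening order in free catalyst as 1:

ochre G = 2.25; green G = 1.90

Green lags and took longer, so I read a clock loss, the fractional drop in reach per extra hour at equal catalyst-time:

λ = ln(ochre G / green G) / extra hours = 0.00261 h⁻¹

This is a reading, with the scatter of two readings in it.

The red run at 160 h has the catalyst-time of green at 69.2 h. Interpolating green there gives my ceiling:

green G = 1.34 at 64 h, 1.68 at 96 h

G = 1.40, x = 49.3 %

At 160 h green reaches 2.01 on half the catalyst of ochre, which reaches 3.02. Reach per unit of catalyst is thus higher at the lower charge. Scaling green's reach to the red charge gives my floor: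

G = 0.867, x = 38.9 %

Charging the ceiling with the red run's extra hours tightens it:

G = 1.10, x = 44.2 %

The forecast puts the order at 1 and the red run at 44 %, and of the order it says: “That ratio of about 2 for a twofold catalyst change means the opening order is about 1”. Its value stands inside my bracket.

The flask gives order 0.99 and 44.6 %.

    free catalyst + starting material ⇌ catalyst-substrate complex, settled at all times (1.740 L mol⁻¹)
    catalyst-substrate complex + reagent → product + free catalyst (41.76 L mol⁻¹ h⁻¹)
    2 free catalyst → 2 spent catalyst (2.268 L mol⁻¹ h⁻¹)
    starting material → decomposed substrate (0.005652 h⁻¹)

The clock loss in the red run is the path from starting material to decomposed substrate. The red run's reach of 1.12, with λ undone over its 160 h, becomes 1.70. That reach means x = 53.6 %. The red run without that path gives 54.0 %.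

(The earlier runs and the new flask stem from a simulated flask from invented constants; the scatter is artificial.)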